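Reagent over substrate charged stands at 1.00 in Wednesday's flask and at 1.00 in Saturday's.

| flask | substrate | reagent | remark | time |
|---|---|---|---|---|
| south-east | 0.50 M | 0.57 M | run made earlier |  |
| south | 0.50 M | 2.7 M | run made earlier |  |
| north-east | 0.90 M | 0.50 M | run made earlier |  |
| Wednesday's | 0.50 M | 0.500 M |  | 4.0 min |
| Saturday's | 2.0 M | 2.00 M |  | 8.0 min |

| run | time / min | target / % | substrate / % |
|---|---|---|---|
| south-east | 0.333 | 0 | 74.9 |
| south-east | 1.00 | 2.1 | 48.6 |
| south-east | 2.00 | 6.6 | 31.6 |
| south-east | 3.00 | 10.2 | 23.3 |
| south | 0.250 | 1.3 | 37.2 |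
| south | 0.500 | 5.4 | 15.4 |
| south | 1.33 | 26.0 | 1.0 |
| south | 3.00 | 50.6 | 0 |
| north-east | 0.333 | 0.3 | 78.4 |
| north-east | 1.00 | 0.8 | 59.4 |
| north-east | 2.00 | 2.8 | 47.8 |
| north-east | 3.00 | 4.4 | 42.5 |

(readings scatter by 0.3 percentage points)

- the numbers in the tables scatter by 0.3 percentage points (one standard deviation)

1. which one finishes higher in amount of target, in percent of the substrate charged ("neither" within 2 percentage points) (Wednesday's / Saturday's / neither)
2. amount of target at the end, in percent of the substrate charged, Wednesday's
3. amount of target at the end, in percent of the substrate charged, Saturday's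

Follow one substrate molecule. Its chance of surviving the reagent is exp(−x), where x, the exposure, is the natural log of substrate charged over substrate left. An intermediate meets the same reagent, so target is reckoned here to grow with x. The last south-east reading has x = 1.46 and target 10.2 %. That makes the target fraction per unit of exposure 0.0700. The same reading gives a second-order constant k of 0.0269 M⁻¹ s⁻¹. For equal charges, x is the log of one plus k times charge times time.

At 4.0 min, Wednesday's flask should reach x = 1.44, so it should hold about 23.7 % of its substrate and target 10.1 %. Saturday's has 8.00 times that charge times time, yet x reaches 3.29, up by a factor of 2.28. So at 8.0 min its target should be 23.0 %, higher. Leave the charges untouched: this reckoning is made for them.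

The forecast names Saturday's, with 12.5 % and 47 %: “Saturday's clearly finishes higher”. The flasks give 11.4 % for Wednesday's and 21.8 % for Saturday's.

    intermediate C ⇌ intermediate D (K = 0.280, k = 0.00590 s⁻¹)
    substrate ⇌ intermediate B (K = 2.90, k = 0.00130 s⁻¹)
    reagent + intermediate A ⇌ intermediate C (K = 50.0 M⁻¹, k = 0.0160 M⁻¹ s⁻¹)
    intermediate C → target (k = 0.0130 s⁻¹)
    intermediate C ⇌ intermediate E (K = 2.20, k = 0.0120 s⁻¹)
    substrate + reagent → intermediate A (k = 0.0260 M⁻¹ s⁻¹)

Saturday's flask keeps 15.1 % of its substrate against the 3.73 % reckoned, so its exposure is 1.89, not 3.29. Target per unit of exposure, taken on the substrate each flask keeps, comes to 0.0775 in Wednesday's and 0.115 in Saturday's, against 0.0700 from the south-east run. The shrinking supply of reagent, together with the time given, holds Wednesday's at 11.4 %: with reagent held at its charge that flask gives 30.5 %, and ten times as long gives 29.9 %.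

The neighbour of Wednesday's charged with 0.30 M of reagent has x = 0.736 by the same constant, so 5.15 % target is expected. That flask gives 4.66 %.

(The numbers in the tables are calculated with made-up constants; noise was put on by code.)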